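**Plan**
Isochroman numbering is used for the core: C1 is the acetal carbon, O2 the ring oxygen, C3 the carbinol carbon on isoquinoline C7, C4 the acetyl-bearing carbon. The enabling feature is that C1 and the acetyl carbon on C4 are the two ends of the C2=C3 bond of a 2-methyl-1H-indene fused to ring A, with C4 as its sp3 carbon. The retrosynthesis therefore cuts C1–O2 and C1–O(isoquinoline C6) and rejoins C1 to the acetyl carbon.
Next the indene alkene is cut (ring-closing metathesis), then C3–C4 (allylboration). This leaves a 6-silyloxyisoquinoline-7-carbaldehyde and an (E)-3-aryl-2-methylallyl metal; both arenes go back to one bromo aldehyde made from 4-bromo-2,6-dimethoxybenzaldehyde.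
Forward: common arene; isoquinoline ring (Sonogashira coupling, ammonia) on one half and the allyl unit on the other; C3–C4 bond; ring A aldehyde unmasked; five-membered ring closed; ozonolysis with acetalisation closes the isochroman and 1,3-dioxane rings in the last step.
Stereochemistry: C3 (R) and C4 (S) are set together in the allylboration (the Ipc groups choose the aldehyde face, the (E)-allylborane in a chair transition state gives the anti pair). C1 (R) follows from C3 through the bridge, and C4 carries no enolisable carbonyl until the final step.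

Key step: step 17

Remark on the chemistry: the (−)-α-pinene-derived allylborane is taken to attack the Re face of the aryl aldehyde, as this reagent class does with benzaldehyde; the mirror-image reagent would be used if the opposite sense were found.

**Route**

Step 1
Reactants: 1 4-bromo-2,6-dimethoxybenzaldehyde
Product: 2 4-bromo-2,6-dihydroxybenzaldehyde
Conditions: BBr3 (3 equiv), CH2Cl2, −78 °C to rt; H2O
Reagents that add atoms: none
Why: Lewis acid cleavage of both aryl methyl ethers (the first assisted by chelation to the formyl oxygen) should give the symmetric resorcinol aldehyde, so that no choice between the two ring oxygens has to be made at this stage.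

Step 2
Reactants: 2 4-bromo-2,6-dihydroxybenzaldehyde
Product: 3 5-bromo-2-(hydroxymethyl)benzene-1,3-diol
Conditions: NaBH4, THF/H2O, 0 °C; pH 6 work-up, used crude
Reagents that add atoms: none
Why: Borohydride reduction of the aldehyde should give the benzylic alcohol, which is carried on at once because 2-hydroxybenzyl alcohols form quinone methides under acid.

Step 3
Reactants: 3 5-bromo-2-(hydroxymethyl)benzene-1,3-diol
Product: 4 7-bromo-2,2-dimethyl-4H-1,3-benzodioxin-5-ol
Conditions: 2,2-dimethoxypropane, PPTS (cat.), acetone, rt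
Reagents that add atoms: 2,2-dimethoxypropane COC(C)(C)OC
Why: Acid-catalysed transacetalisation should give the six-membered isopropylidene acetal across the benzylic hydroxyl and one of the two equivalent phenols, which tells the ring oxygens apart without any selectivity issue.

Step 4
Reactants: 4 7-bromo-2,2-dimethyl-4H-1,3-benzodioxin-5-ol
Product: 5 7-bromo-5-hydroxy-2,2-dimethyl-4H-1,3-benzodioxine-6-carbaldehyde
Conditions: MgCl2, Et3N, paraformaldehyde, MeCN, reflux
Reagents that add atoms: formaldehyde (as paraformaldehyde) C=O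
Why: In this Casnati–Skattebøl ortho-formylation the magnesium phenoxide should deliver formaldehyde to the only free ortho position (C6, between OH and Br), and a second formaldehyde oxidises the benzylic alkoxide by hydride transfer.

Step 5
Reactants: 5 7-bromo-5-hydroxy-2,2-dimethyl-4H-1,3-benzodioxine-6-carbaldehyde
Product: 6 7-bromo-5-methoxy-2,2-dimethyl-4H-1,3-benzodioxine-6-carbaldehyde
Conditions: MeI, K2CO3, DMF, rt
Reagents that add atoms: iodomethane CI
Why: Williamson O-methylation of the chelated phenol should place the methoxy group next to the new formyl group, the arrangement that both halves of the target need.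

Step 6
Reactants: 6 7-bromo-5-methoxy-2,2-dimethyl-4H-1,3-benzodioxine-6-carbaldehyde
Product: 8 isopropylidene acetal (O6 and 7-CH2O) of 7-(hydroxymethyl)-8-methoxy-3-methylisoquinolin-6-ol, via alkynyl aldehyde 7 (not isolated)
Conditions: propyne (1 M in THF), PdCl2(PPh3)2 (3 mol %), CuI (5 mol %), Et3N, DMF, 50 °C, sealed tube; then NH3 (7 M in MeOH), 80 °C
Reagents that add atoms: propyne CC#C; ammonia N
Why: Sonogashira coupling at the bromide ortho to the formyl group, then condensation with ammonia and 6-endo-dig cyclisation of the NH-imine onto the copper-activated alkyne (nitrogen to the methyl-bearing carbon), should give the 3-methylisoquinoline.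

Step 7
Reactants: 8 isopropylidene acetal of 7-(hydroxymethyl)-8-methoxy-3-methylisoquinolin-6-ol
Product: 9 7-(hydroxymethyl)-8-methoxy-3-methylisoquinolin-6-ol
Conditions: 1 M HCl, THF, rt; NaHCO3 to pH 7
Reagents that add atoms: none
Why: Aqueous acid hydrolysis of the benzodioxine acetal should free the phenol and the benzylic alcohol.

Step 8
Reactants: 9 7-(hydroxymethyl)-8-methoxy-3-methylisoquinolin-6-ol
Product: 10 6-hydroxy-8-methoxy-3-methylisoquinoline-7-carbaldehyde
Conditions: MnO2, acetone/CH2Cl2, rt
Reagents that add atoms: none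
Why: MnO2 oxidation of the 2-hydroxybenzyl alcohol should stop at the aldehyde and leave the phenol and the heterocycle untouched.

Step 9
Reactants: 10 6-hydroxy-8-methoxy-3-methylisoquinoline-7-carbaldehyde
Product: 11 6-[(tert-butyldimethylsilyl)oxy]-8-methoxy-3-methylisoquinoline-7-carbaldehyde
Conditions: TBSCl, imidazole, DMF, rt
Reagents that add atoms: tert-butyldimethylsilyl chloride CC(C)(C)[Si](C)(C)Cl
Why: Imidazole-promoted silylation masks the phenol, which would otherwise protonolyse the allylborane of step 13 and would be exposed to ozone in step 17.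

Step 10
Reactants: 6 7-bromo-5-methoxy-2,2-dimethyl-4H-1,3-benzodioxine-6-carbaldehyde
Product: 12 7-bromo-6-ethenyl-5-methoxy-2,2-dimethyl-4H-1,3-benzodioxine
Conditions: Ph3PCH3Br, KOtBu, THF, 0 °C to rt
Reagents that add atoms: methyltriphenylphosphonium bromide C[P+](c1ccccc1)(c1ccccc1)c1ccccc1.[Br-]
Why: Wittig methylenation should turn the formyl group into the styrenyl vinyl group whose inner carbon later becomes C3 of the indene and C1 of the target.

Step 11
Reactants: 12 7-bromo-6-ethenyl-5-methoxy-2,2-dimethyl-4H-1,3-benzodioxine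
Product: 14 1-(6-ethenyl-5-methoxy-2,2-dimethyl-4H-1,3-benzodioxin-7-yl)-2-methylprop-2-en-1-ol (racemic), via aryllithium 13 (not isolated)
Conditions: n-BuLi, THF, −78 °C; methacrolein, −78 to −20 °C; H2O
Reagents that add atoms: methacrolein CC(=C)C=O
Why: Bromine–lithium exchange and 1,2-addition of the aryllithium to methacrolein should bring in all carbons of the allyl unit in one operation, the racemic carbinol centre being erased in the next step.

Step 12
Reactants: 14 1-(6-ethenyl-5-methoxy-2,2-dimethyl-4H-1,3-benzodioxin-7-yl)-2-methylprop-2-en-1-ol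
Product: 16 7-[(1E)-3-chloro-2-methylprop-1-en-1-yl]-6-ethenyl-5-methoxy-2,2-dimethyl-4H-1,3-benzodioxine, via mesylate 15 (not isolated)
Conditions: MsCl, Et3N, THF, −20 °C; then LiCl, DMF, 0 °C to rt
Reagents that add atoms: lithium chloride [Li+].[Cl-]
Why: Mesylation followed by chloride substitution with allylic transposition (SN2′ and ion-pair equilibration under excess chloride) should give the conjugated primary chloride, and any secondary isomer left behind gives the same allylmagnesium reagent in step 13.

Step 13
Reactants: 16 7-[(1E)-3-chloro-2-methylprop-1-en-1-yl]-6-ethenyl-5-methoxy-2,2-dimethyl-4H-1,3-benzodioxine; 11 6-[(tert-butyldimethylsilyl)oxy]-8-methoxy-3-methylisoquinoline-7-carbaldehyde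
Product: 19 (1R,2S)-1-{6-[(tert-butyldimethylsilyl)oxy]-8-methoxy-3-methylisoquinolin-7-yl}-2-(6-ethenyl-5-methoxy-2,2-dimethyl-4H-1,3-benzodioxin-7-yl)-3-methylbut-3-en-1-ol, via allylmagnesium chloride 17 (not isolated), via allyl(diisopinocampheyl)borane 18 (not isolated)
Conditions: Mg turnings, THF, 0 °C (slow addition of 16); (+)-Ipc2BOMe, Et2O, −78 °C to rt; 11, −78 to −20 °C; NaOAc, H2O2, 0 °C
Reagents that add atoms: none
Why: In this Brown asymmetric allylboration the Grignard reagent is transmetallated to the allyl(diisopinocampheyl)borane, which settles by 1,3-boron shift as the (E)-primary isomer and adds through a closed chair transition state, the equatorial γ-aryl group giving the anti pair (2S relative to 1R) and the (−)-α-pinene-derived Ipc groups directing attack to the Re face of the aldehyde (1R), a stoichiometric boron reagent being chosen because it tolerates the basic isoquinoline nitrogen that would neutralise an acid catalyst.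

Step 14
Reactants: 19 the (1R,2S) acetonide-protected diene carbinol
Product: 20 (1R,2S)-1-{6-[(tert-butyldimethylsilyl)oxy]-8-methoxy-3-methylisoquinolin-7-yl}-2-[2-ethenyl-5-hydroxy-4-(hydroxymethyl)-3-methoxyphenyl]-3-methylbut-3-en-1-ol
Conditions: 1 M HCl, THF, 0 °C to rt; NaHCO3
Reagents that add atoms: none
Why: Acid hydrolysis of the benzodioxine acetal is done here, while the future C4 is still a non-enolisable allylic centre, and the aryl silyl ether and the two terminal alkenes should tolerate dilute acid.

Step 15
Reactants: 20 the (1R,2S) diene triol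
Product: 21 4-[(3S,4R)-4-{6-[(tert-butyldimethylsilyl)oxy]-8-methoxy-3-methylisoquinolin-7-yl}-4-hydroxy-2-methylbut-1-en-3-yl]-5-ethenyl-2-hydroxy-6-methoxybenzaldehyde
Conditions: MnO2, CH2Cl2, rt
Reagents that add atoms: none
Why: MnO2 should oxidise the primary 2-hydroxybenzyl alcohol to the ring A aldehyde, while the secondary carbinol, flanked by two ortho substituents and a branched neighbour, is not oxidised at a useful rate.

Step 16
Reactants: 21 the diene aldehyde
Product: 22 (1S)-1-[(R)-{6-[(tert-butyldimethylsilyl)oxy]-8-methoxy-3-methylisoquinolin-7-yl}(hydroxy)methyl]-6-hydroxy-4-methoxy-2-methyl-1H-indene-5-carbaldehyde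
Conditions: second-generation Hoveyda–Grubbs catalyst RuCl2(SIMes)(=CH-C6H4-2-OiPr) (10 mol %), 1,4-benzoquinone (20 mol %), toluene, 60 °C
Reagents that add atoms: none
Why: Ring-closing metathesis of the styrenyl vinyl group with the isopropenyl group should close the five-membered ring as the trisubstituted C2=C3 bond of a 2-methyl-1H-indene with loss of ethene, benzoquinone suppressing hydride-induced double-bond migration and the neutral medium leaving the acidic C1–H and both stereocentres untouched.

Step 17
Reactants: 22 the indene carbinol aldehyde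
Product: 25 CNP0584953.1, via keto dialdehyde 23 (not isolated), via lactol 24 (not isolated)
Conditions: O3, CH2Cl2/MeOH (5:1), Sudan Red 7B, −78 °C; Me2S, −78 °C to rt; then HF·pyridine, THF, 0 °C to rt
Reagents that add atoms: ozone O=[O+][O-]
Why: Ozone adds to the C2=C3 bond of the indene, the only non-aromatic alkene in 22, and reduction with Me2S gives the methyl ketone on C4 and an aryl aldehyde on the neighbouring ring A carbon (23), to which the C3 hydroxyl adds in a 6-exo-trig closure that forms C1–O2 and the isochroman ring as its lactol. HF·pyridine then removes the silyl group and, as a mild acid, ionises lactol 24 to a benzylic oxocarbenium ion (stabilised by the ortho methoxy and para hydroxy groups of ring A) that the freed C6 phenol traps in a 6-endo-trig closure, forming C1–O(aryl) and the 1,3-dioxane ring. The closest known reaction type is the ozonolysis of indenes to 2-(2-oxoalkyl)benzaldehydes followed by lactol formation and acid-catalysed acetal exchange with neighbouring hydroxyl groups. The only new stereocentre, C1, is fixed as R by C3, because the aryloxy bridge can reach the cationic carbon only from the face on which the isoquinoline sits, while C3 and C4 pass through unchanged since the indene kept C4 free of an enolisable carbonyl until this last step. The step needs cleavage of the alkene beside three oxygenated arenes, secured by the higher rate of the trisubstituted styrenyl bond, the formyl group that deactivates the ring A phenol, the silyl ether on the isoquinoline oxygen and the dye end point, and it needs acetalisation at the aldehyde and not the ketone, secured by the more electrophilic formyl carbon and the stabilised oxocarbenium ion. Because the indene releases no one-carbon fragment, no formaldehyde is present that could tie the hydroxyl and phenol pair into a formal.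

**Compound list**

1 | 4-bromo-2,6-dimethoxybenzaldehyde | COc1cc(Br)cc(OC)c1C=O | starting material
2 | 4-bromo-2,6-dihydroxybenzaldehyde | O=Cc1c(O)cc(Br)cc1O | intermediate
3 | 5-bromo-2-(hydroxymethyl)benzene-1,3-diol | OCc1c(O)cc(Br)cc1O | intermediate
4 | 7-bromo-2,2-dimethyl-4H-1,3-benzodioxin-5-ol | CC1(C)OCc2c(O)cc(Br)cc2O1 | intermediate
5 | 7-bromo-5-hydroxy-2,2-dimethyl-4H-1,3-benzodioxine-6-carbaldehyde | CC1(C)OCc2c(O)c(C=O)c(Br)cc2O1 | intermediate
6 | 7-bromo-5-methoxy-2,2-dimethyl-4H-1,3-benzodioxine-6-carbaldehyde | COc1c(C=O)c(Br)cc2OC(C)(C)OCc12 | intermediate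
7 | 5-methoxy-2,2-dimethyl-7-(prop-1-yn-1-yl)-4H-1,3-benzodioxine-6-carbaldehyde | CC#Cc1cc2OC(C)(C)OCc2c(OC)c1C=O | intermediate
8 | isopropylidene acetal (bridging O6 and the 7-CH2O group) of 7-(hydroxymethyl)-8-methoxy-3-methylisoquinolin-6-ol | COc1c2cnc(C)cc2cc2OC(C)(C)OCc12 | intermediate
9 | 7-(hydroxymethyl)-8-methoxy-3-methylisoquinolin-6-ol | COc1c(CO)c(O)cc2cc(C)ncc12 | intermediate
10 | 6-hydroxy-8-methoxy-3-methylisoquinoline-7-carbaldehyde | COc1c(C=O)c(O)cc2cc(C)ncc12 | intermediate
11 | 6-[(tert-butyldimethylsilyl)oxy]-8-methoxy-3-methylisoquinoline-7-carbaldehyde | COc1c(C=O)c(O[Si](C)(C)C(C)(C)C)cc2cc(C)ncc12 | intermediate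
12 | 7-bromo-6-ethenyl-5-methoxy-2,2-dimethyl-4H-1,3-benzodioxine | COc1c(C=C)c(Br)cc2OC(C)(C)OCc12 | intermediate
13 | (6-ethenyl-5-methoxy-2,2-dimethyl-4H-1,3-benzodioxin-7-yl)lithium | COc1c(C=C)c([Li])cc2OC(C)(C)OCc12 | intermediate
14 | 1-(6-ethenyl-5-methoxy-2,2-dimethyl-4H-1,3-benzodioxin-7-yl)-2-methylprop-2-en-1-ol (racemic) | COc1c(C=C)c(C(O)C(C)=C)cc2OC(C)(C)OCc12 | intermediate
15 | methanesulfonate of 14 | COc1c(C=C)c(C(OS(C)(=O)=O)C(C)=C)cc2OC(C)(C)OCc12 | intermediate
16 | 7-[(1E)-3-chloro-2-methylprop-1-en-1-yl]-6-ethenyl-5-methoxy-2,2-dimethyl-4H-1,3-benzodioxine | COc1c(C=C)c(/C=C(\C)CCl)cc2OC(C)(C)OCc12 | intermediate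
17 | [(2E)-3-(6-ethenyl-5-methoxy-2,2-dimethyl-4H-1,3-benzodioxin-7-yl)-2-methylprop-2-en-1-yl]magnesium chloride | COc1c(C=C)c(/C=C(\C)C[Mg]Cl)cc2OC(C)(C)OCc12 | intermediate
18 | B-[(2E)-3-(6-ethenyl-5-methoxy-2,2-dimethyl-4H-1,3-benzodioxin-7-yl)-2-methylprop-2-en-1-yl]diisopinocampheylborane (Ipc groups from (−)-α-pinene) | COc1c(C=C)c(/C=C(\C)CB([C@H]3C[C@H]4C[C@@H]([C@@H]3C)C4(C)C)[C@H]3C[C@H]4C[C@@H]([C@@H]3C)C4(C)C)cc2OC(C)(C)OCc12 | intermediate
19 | (1R,2S)-1-{6-[(tert-butyldimethylsilyl)oxy]-8-methoxy-3-methylisoquinolin-7-yl}-2-(6-ethenyl-5-methoxy-2,2-dimethyl-4H-1,3-benzodioxin-7-yl)-3-methylbut-3-en-1-ol | COc1c([C@H](O)[C@@H](C(C)=C)c3cc4OC(C)(C)OCc4c(OC)c3C=C)c(O[Si](C)(C)C(C)(C)C)cc2cc(C)ncc12 | intermediate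
20 | (1R,2S)-1-{6-[(tert-butyldimethylsilyl)oxy]-8-methoxy-3-methylisoquinolin-7-yl}-2-[2-ethenyl-5-hydroxy-4-(hydroxymethyl)-3-methoxyphenyl]-3-methylbut-3-en-1-ol | COc1c([C@H](O)[C@@H](C(C)=C)c3cc(O)c(CO)c(OC)c3C=C)c(O[Si](C)(C)C(C)(C)C)cc2cc(C)ncc12 | intermediate
21 | 4-[(3S,4R)-4-{6-[(tert-butyldimethylsilyl)oxy]-8-methoxy-3-methylisoquinolin-7-yl}-4-hydroxy-2-methylbut-1-en-3-yl]-5-ethenyl-2-hydroxy-6-methoxybenzaldehyde | COc1c([C@H](O)[C@@H](C(C)=C)c3cc(O)c(C=O)c(OC)c3C=C)c(O[Si](C)(C)C(C)(C)C)cc2cc(C)ncc12 | intermediate
22 | (1S)-1-[(R)-{6-[(tert-butyldimethylsilyl)oxy]-8-methoxy-3-methylisoquinolin-7-yl}(hydroxy)methyl]-6-hydroxy-4-methoxy-2-methyl-1H-indene-5-carbaldehyde | COc1c([C@H](O)[C@H]3C(C)=Cc4c(OC)c(C=O)c(O)cc43)c(O[Si](C)(C)C(C)(C)C)cc2cc(C)ncc12 | intermediate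
23 | 6-[(1R,2S)-1-{6-[(tert-butyldimethylsilyl)oxy]-8-methoxy-3-methylisoquinolin-7-yl}-1-hydroxy-3-oxobutan-2-yl]-4-hydroxy-2-methoxybenzene-1,3-dicarbaldehyde (in equilibrium with its lactol) | COc1c([C@H](O)[C@@H](C(C)=O)c3cc(O)c(C=O)c(OC)c3C=O)c(O[Si](C)(C)C(C)(C)C)cc2cc(C)ncc12 | intermediate
24 | (3R,4S)-4-acetyl-1,6-dihydroxy-3-(6-hydroxy-8-methoxy-3-methylisoquinolin-7-yl)-8-methoxy-3,4-dihydro-1H-2-benzopyran-7-carbaldehyde (lactol, both C1 epimers) | COc1c(C=O)c(O)cc2c1C(O)O[C@@H](c1c(O)cc3cc(C)ncc3c1OC)[C@H]2C(C)=O | intermediate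
25 | CNP0584953.1: (1R,3R,4S)-4-acetyl-6-hydroxy-8-methoxy-3,4-dihydro-1H-2-benzopyran-7-carbaldehyde whose C1 is bonded to O6 and whose C3 is bonded to C7 of 8-methoxy-3-methylisoquinoline (1,3-dioxane bridge) | COc1c(C=O)c(O)cc2c1[C@H]1Oc3cc4cc(C)ncc4c(OC)c3[C@H](O1)[C@H]2C(C)=O | target

**Step count and risks**

Total step count: 17. Longest linear sequence: 14 steps (steps 1–5, 6–9, 13–17).

Step 13. Homocoupling of the allylic chloride during formation of the magnesium reagent, or erosion of facial selectivity at the hindered, nitrogen-containing aldehyde, may lower the amount or the optical purity of 19. The fallback sets out from 14 and comes back at 19. Alcohol 14 is borylated directly (B2pin2, [Pd(MeCN)4](BF4)2 as catalyst, DMSO/MeOH) to the linear pinacol allylboronate F1. F1 adds to 11 on warming through the same chair transition state, anti-selective but racemic, so 19 forms together with its (1S,2R) enantiomer F2, which is removed by preparative chromatography on a chiral stationary phase.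

Step 16. The ruthenium carbene may be arrested by chelation (isoquinoline nitrogen, salicylaldehyde unit), ring closure between a doubly ortho-substituted styrene and a hindered 1,1-disubstituted alkene may stall, or ruthenium hydrides may move the new double bond into the tetrasubstituted position. The fallback sets out from 21 and comes back at 23; it makes no new compound (F0). Both terminal alkenes of 21 are cleaved by the Lemieux–Johnson procedure (OsO4 as catalyst, NaIO4, 2,6-lutidine, dioxane/H2O), which should give keto dialdehyde 23 directly. The formaldehyde released is washed out before the HF·pyridine stage of step 17 is carried out.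

Step 17. Ozone may over-oxidise the oxygenated arenes, and in the acidic fluoride stage C4 may epimerise or the aldol unit may fragment before the acetal has closed. The fallback sets out from 22 and comes back at 24, separating deprotection, oxidation and acid. The silyl group is removed first with acetic acid-buffered TBAF (THF, 0 °C) to give the free phenol F3. OsO4 (catalytic) with NMO then dihydroxylates the indene alkene from the face opposite the C1 side chain to give the cis-diol F4. NaIO4 in buffered aqueous THF cleaves F4 to the keto dialdehyde, which closes to lactol 24. A catalytic amount of PPTS in CH2Cl2 should then be enough to close the bridged acetal 25.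

**Further compounds**

F1 | step 13 | 2-[(2E)-3-(6-ethenyl-5-methoxy-2,2-dimethyl-4H-1,3-benzodioxin-7-yl)-2-methylprop-2-en-1-yl]-4,4,5,5-tetramethyl-1,3,2-dioxaborolane | COc1c(C=C)c(/C=C(\C)CB3OC(C)(C)C(C)(C)O3)cc2OC(C)(C)OCc12
F2 | step 13 | (1S,2R) enantiomer of 19 | COc1c([C@@H](O)[C@H](C(C)=C)c3cc4OC(C)(C)OCc4c(OC)c3C=C)c(O[Si](C)(C)C(C)(C)C)cc2cc(C)ncc12
F0 | step 16 | none | none
F3 | step 17 | (1S)-6-hydroxy-1-[(R)-hydroxy(6-hydroxy-8-methoxy-3-methylisoquinolin-7-yl)methyl]-4-methoxy-2-methyl-1H-indene-5-carbaldehyde | COc1c([C@H](O)[C@H]3C(C)=Cc4c(OC)c(C=O)c(O)cc43)c(O)cc2cc(C)ncc12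
F4 | step 17 | 2,3-cis-diol of F3 (2,3-dihydro-1H-indene-2,3-diol, both hydroxyls on the face opposite the C1 side chain) | COc1c([C@H](O)[C@H]3[C@](C)(O)[C@H](O)c4c(OC)c(C=O)c(O)cc43)c(O)cc2cc(C)ncc12
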